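The strategy rests on ring A. The phenol carbon C2 lies between C1 (3,4-dimethoxyphenyl) and C3 (formyl carbon), so C2 is treated as the carbonyl carbon of a ketene O=C2=C1(Ar). This ketene is conjugated through the ring B bond C8a=C4a with an alkene C4=C3, and the key cut is C2–C3 (six-electron electrocyclization, then enolization).
Functional group changes come first in the retrosynthesis: the C3 formyl group goes back to a methyl ester (reduction, benzylic oxidation), and the 7-OH goes back to an isopropyl ether that is removed last.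
The ketene comes from a diarylacetic acid. C4=C3 and the ester carbon come from a Wittig reaction on the ring B aldehyde, and C1–C8a comes from a palladium-catalysed α-arylation of tert-butyl homoveratrate with an acetal-masked 2-bromobenzaldehyde.
The 7-O/8-OMe pattern is fixed at the outset by directed bromination of vanillin isopropyl ether at C2.
Ring order: ring B and the pendant ring are bought as benzenes, and ring A is the only ring built and is closed last.

Key step: step 9

Assumption: the naphthalene locants of the target (C1 aryl, C2 OH, C3 CHO, C7 OH, C8 OMe) are used for the same atoms in all open-chain precursors; vanillin isopropyl ether, homoveratric acid and the stabilised ylide are taken as commercial.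

Step 1
Reactants: 1 4-isopropoxy-3-methoxybenzaldehyde
Product: 5 2-bromo-4-isopropoxy-3-methoxybenzaldehyde, via lithium amino alkoxide 2 (not isolated), via C2-lithiated amino alkoxide 3 (not isolated), via C2-brominated amino alkoxide 4 (not isolated)
Conditions: MeNHCH2CH2NMe2, n-BuLi, THF, −20 °C, then 1; n-BuLi (2–3 equiv), −20 to 0 °C; BrCl2C–CCl2Br, −78 °C to rt; aq. HCl
Reagents that add atoms: 1,2-dibromo-1,1,2,2-tetrachloroethane, BrC(Cl)(Cl)C(Cl)(Cl)Br
Why: Directed ortho-metalation through an in situ α-amino alkoxide: the lithium amide adds to the formyl group, the chelating side arm of 2 and the C3 methoxy group together steer n-BuLi to the C2–H between them, aryllithium 3 takes bromine from the polyhaloethane, and acid then releases the aldehyde, so the later 7-O/8-OMe pattern is fixed here.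

Step 2
Reactants: 5 2-bromo-4-isopropoxy-3-methoxybenzaldehyde
Product: 6 2-(2-bromo-4-isopropoxy-3-methoxyphenyl)-1,3-dioxolane
Conditions: HOCH2CH2OH, TsOH·H2O (cat.), toluene, Dean–Stark, reflux
Reagents that add atoms: ethylene glycol, OCCO
Why: Acid-catalysed acetalization driven by azeotropic removal of water, which leaves the aryl bromide and both aryl ethers untouched and masks the electrophilic formyl group before the enolate chemistry.

Step 3
Reactants: 7 3,4-dimethoxyphenylacetic acid (homoveratric acid)
Product: 8 tert-butyl 2-(3,4-dimethoxyphenyl)acetate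
Conditions: Cl3CC(=NH)Ot-Bu (2 equiv), CH2Cl2–cyclohexane, rt
Reagents that add atoms: tert-butyl 2,2,2-trichloroacetimidate, CC(C)(C)OC(=N)C(Cl)(Cl)Cl
Why: Trichloroacetimidate esterification, in which the acid protonates the imidate and the carboxylate captures the tert-butyl cation under conditions too mild to alkylate the dimethoxyphenyl ring, gives an ester that resists Claisen self-condensation in step 4 and is orthogonal to the later methyl ester.

Step 4
Reactants: 6 2-(2-bromo-4-isopropoxy-3-methoxyphenyl)-1,3-dioxolane; 8 tert-butyl 2-(3,4-dimethoxyphenyl)acetate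
Product: 10 tert-butyl 2-(3,4-dimethoxyphenyl)-2-[6-(1,3-dioxolan-2-yl)-3-isopropoxy-2-methoxyphenyl]acetate (racemic), via lithium enolate 9 (not isolated)
Conditions: 8, LiN(SiMe3)2 (2.3 equiv), toluene, rt; then 6, Pd(dba)2 (5 mol %), P(t-Bu)3 (5 mol %), rt to 80 °C; aq. NH4Cl
Reagents that add atoms: none
Why: Palladium-catalysed α-arylation of an ester enolate: zerovalent palladium carrying the bulky, electron-rich P(t-Bu)3 inserts into the doubly flanked C–Br bond, enolate 9 replaces bromide and the crowding speeds C–C reductive elimination, while the acetal rules out aldol chemistry, the excess base stores the more acidic product as its enolate, and the new diarylmethine centre is racemic, which is harmless because it becomes sp2 in step 9.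

Step 5
Reactants: 10 tert-butyl 2-(3,4-dimethoxyphenyl)-2-[6-(1,3-dioxolan-2-yl)-3-isopropoxy-2-methoxyphenyl]acetate
Product: 11 tert-butyl 2-(3,4-dimethoxyphenyl)-2-(6-formyl-3-isopropoxy-2-methoxyphenyl)acetate (racemic)
Conditions: PPTS (cat.), acetone–H2O (10:1), 45 °C
Reagents that add atoms: water, O
Why: Mild acid-catalysed acetal hydrolysis: the aryl dioxolane, activated by the para isopropoxy group, ionises under pyridinium catalysis that is far too weak to cleave the tert-butyl ester or to promote Friedel–Crafts (Bradsher-type) attack of the dimethoxyphenyl ring on the freed formyl group.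

Step 6
Reactants: 11 tert-butyl 2-(3,4-dimethoxyphenyl)-2-(6-formyl-3-isopropoxy-2-methoxyphenyl)acetate; 12 methyl (triphenylphosphoranylidene)acetate
Product: 13 methyl (E)-3-[2-[2-tert-butoxy-1-(3,4-dimethoxyphenyl)-2-oxoethyl]-4-isopropoxy-3-methoxyphenyl]acrylate (racemic at the diarylmethine carbon)
Conditions: toluene, 90 °C
Reagents that add atoms: none
Why: Wittig olefination with a stabilised ylide, which under neutral, salt-free conditions should give the E-cinnamate and is not basic enough to deprotonate the diarylmethine position.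

Step 7
Reactants: 13 methyl (E)-3-[2-[2-tert-butoxy-1-(3,4-dimethoxyphenyl)-2-oxoethyl]-4-isopropoxy-3-methoxyphenyl]acrylate
Product: 14 2-(3,4-dimethoxyphenyl)-2-[3-isopropoxy-2-methoxy-6-[(E)-3-methoxy-3-oxoprop-1-enyl]phenyl]acetic acid (racemic)
Conditions: CF3CO2H–CH2Cl2 (1:4), 0 °C to rt
Reagents that add atoms: none
Why: Acidolysis of the tert-butyl ester by alkyl–oxygen cleavage, a path closed to the methyl ester, the methyl ethers and the isopropyl ether, with low temperature and short contact time so that acid-induced addition of the dimethoxyphenyl ring to the cinnamate does not start.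

Step 8
Reactants: 14 2-(3,4-dimethoxyphenyl)-2-[3-isopropoxy-2-methoxy-6-[(E)-3-methoxy-3-oxoprop-1-enyl]phenyl]acetic acid
Product: 15 methyl (E)-3-[2-[2-chloro-1-(3,4-dimethoxyphenyl)-2-oxoethyl]-4-isopropoxy-3-methoxyphenyl]acrylate (the acid chloride, racemic)
Conditions: (COCl)2 (1.5 equiv), DMF (cat.), CH2Cl2, 0 °C to rt; evaporate, use crude
Reagents that add atoms: oxalyl chloride, O=C(Cl)C(=O)Cl
Why: Acid chloride formation through the Vilsmeier-type chloroiminium salt from DMF and oxalyl chloride, which works at or below room temperature, gives only gaseous by-products and leaves the acrylate and the ethers alone.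

Step 9
Reactants: 15 methyl (E)-3-[2-[2-chloro-1-(3,4-dimethoxyphenyl)-2-oxoethyl]-4-isopropoxy-3-methoxyphenyl]acrylate
Product: 18 methyl 1-(3,4-dimethoxyphenyl)-2-hydroxy-7-isopropoxy-8-methoxynaphthalene-3-carboxylate, via diarylketene 16 (not isolated), via 3H-naphthalen-2-one 17 (not isolated)
Conditions: Et3N (3 equiv), dry toluene (0.005 M), rt, then 110 °C
Reagents that add atoms: none
Why: Et3N removes the doubly benzylic α-hydrogen of 15 and chloride leaves, the same dehydrochlorination that turns diphenylacetyl chloride into diphenylketene, so that ketene 16 holds the conjugated array O=C2=C1, C8a=C4a (ring B) and C4=C3. On heating, this array undergoes a thermal disrotatory six-electron electrocyclization in which the electrophilic ketene carbon C2 bonds to the acrylate α-carbon C3, which closes the six-membered ring A and gives 17 with ring B momentarily in ortho-quinodimethane form. Et3N then shifts the C3 hydrogen of 17, which is α to both ketone and ester, to oxygen, and this enolization restores both benzenoid rings and makes the sequence irreversible. The closest known reaction type is the dienylketene-to-phenol closure that ends the Danheiser benzannulation and the Et3N-induced benzannulation of activated 3,5-dienoic acids, a family in which arene double bonds are accepted members of the triene (arylvinylketenes to naphthols). No stereocentre survives, since the racemic C1 of 15 becomes sp2 in 16 and the transient C3 centre of 17 is erased by enolization. The step needs only periselectivity (closure rather than ketene dimerization, [2+2] addition or acylation of the product naphthol), and this is secured by the two aryl groups on C1, by high dilution, by the E-alkene that turns hydrogen and not the ester inward, by the 7-isopropoxy group para to C4a that raises the electron density at C3, and by the hindered, hydrogen-bonded OH of 18.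

Step 10
Reactants: 18 methyl 1-(3,4-dimethoxyphenyl)-2-hydroxy-7-isopropoxy-8-methoxynaphthalene-3-carboxylate
Product: 19 1-(3,4-dimethoxyphenyl)-3-(hydroxymethyl)-7-isopropoxy-8-methoxynaphthalen-2-ol
Conditions: LiAlH4 (3 equiv), THF, 0 °C to rt; aq. potassium sodium tartrate
Reagents that add atoms: none
Why: Hydride reduction of a salicylate-type ester: LiAlH4 first deprotonates the naphthol and then takes the ester to the primary alcohol, the aryl ethers are inert, and any naphthol that was O-acylated in step 9 is released at the same time.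

Step 11
Reactants: 19 1-(3,4-dimethoxyphenyl)-3-(hydroxymethyl)-7-isopropoxy-8-methoxynaphthalen-2-ol
Product: 20 1-(3,4-dimethoxyphenyl)-2-hydroxy-7-isopropoxy-8-methoxynaphthalene-3-carbaldehyde
Conditions: activated MnO2 (15 equiv), CH2Cl2, rt
Reagents that add atoms: none
Why: Heterogeneous MnO2 oxidation, selective for benzylic alcohols and established for ortho-hydroxybenzyl alcohols such as 3-(hydroxymethyl)-2-naphthol, should stop at the hydrogen-bonded aldehyde, while the aryl group at C1 blocks oxidative naphthol coupling.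

Step 12
Reactants: 20 1-(3,4-dimethoxyphenyl)-2-hydroxy-7-isopropoxy-8-methoxynaphthalene-3-carbaldehyde
Product: 22 vitrofolal B, via bis(dichloroboryloxy) intermediate 21 (not isolated)
Conditions: BCl3 (3 equiv, 1 M in CH2Cl2), CH2Cl2, −78 to 0 °C; then H2O, 0 °C
Reagents that add atoms: none
Why: Lewis acid dealkylation of an aryl ether: BCl3 binds the ether oxygen and the secondary isopropyl group leaves as 2-chloropropane by an SN1-like path much faster than any methyl group, no methoxy group stands ortho to the carbonyl for chelation-assisted demethylation, and water hydrolyses the boron aryloxides of 21 to the free phenols.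

Compound list
1 | 4-isopropoxy-3-methoxybenzaldehyde (vanillin isopropyl ether) | COc1cc(C=O)ccc1OC(C)C | starting material
2 | lithium [(2-dimethylaminoethyl)(methyl)amino](4-isopropoxy-3-methoxyphenyl)methanolate (racemic, formed in the flask) | [Li+].[O-]C(N(C)CCN(C)C)c1ccc(OC(C)C)c(OC)c1 | intermediate
3 | 2-lithio derivative of 2 (formed in the flask) | [Li+].[O-]C(N(C)CCN(C)C)c1ccc(OC(C)C)c(OC)c1[Li] | intermediate
4 | 2-bromo derivative of 2 (formed in the flask) | [Li+].[O-]C(N(C)CCN(C)C)c1ccc(OC(C)C)c(OC)c1Br | intermediate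
5 | 2-bromo-4-isopropoxy-3-methoxybenzaldehyde | O=Cc1ccc(OC(C)C)c(OC)c1Br | intermediate
6 | 2-(2-bromo-4-isopropoxy-3-methoxyphenyl)-1,3-dioxolane | COc1c(OC(C)C)ccc(C2OCCO2)c1Br | intermediate
7 | 3,4-dimethoxyphenylacetic acid | COc1ccc(CC(=O)O)cc1OC | starting material
8 | tert-butyl 2-(3,4-dimethoxyphenyl)acetate | COc1ccc(CC(=O)OC(C)(C)C)cc1OC | intermediate
9 | lithium enolate of 8 (formed in the flask) | [Li+].[O-]C(OC(C)(C)C)=Cc1ccc(OC)c(OC)c1 | intermediate
10 | tert-butyl 2-(3,4-dimethoxyphenyl)-2-[6-(1,3-dioxolan-2-yl)-3-isopropoxy-2-methoxyphenyl]acetate (racemic) | COc1ccc(C(C(=O)OC(C)(C)C)c2c(C3OCCO3)ccc(OC(C)C)c2OC)cc1OC | intermediate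
11 | tert-butyl 2-(3,4-dimethoxyphenyl)-2-(6-formyl-3-isopropoxy-2-methoxyphenyl)acetate (racemic) | COc1ccc(C(C(=O)OC(C)(C)C)c2c(C=O)ccc(OC(C)C)c2OC)cc1OC | intermediate
12 | methyl (triphenylphosphoranylidene)acetate | COC(=O)C=P(c1ccccc1)(c1ccccc1)c1ccccc1 | starting material
13 | methyl (E)-3-[2-[2-tert-butoxy-1-(3,4-dimethoxyphenyl)-2-oxoethyl]-4-isopropoxy-3-methoxyphenyl]acrylate (racemic) | COC(=O)/C=C/c1ccc(OC(C)C)c(OC)c1C(C(=O)OC(C)(C)C)c1ccc(OC)c(OC)c1 | intermediate
14 | 2-(3,4-dimethoxyphenyl)-2-[3-isopropoxy-2-methoxy-6-[(E)-3-methoxy-3-oxoprop-1-enyl]phenyl]acetic acid (racemic) | COC(=O)/C=C/c1ccc(OC(C)C)c(OC)c1C(C(=O)O)c1ccc(OC)c(OC)c1 | intermediate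
15 | methyl (E)-3-[2-[2-chloro-1-(3,4-dimethoxyphenyl)-2-oxoethyl]-4-isopropoxy-3-methoxyphenyl]acrylate (racemic acid chloride) | COC(=O)/C=C/c1ccc(OC(C)C)c(OC)c1C(C(=O)Cl)c1ccc(OC)c(OC)c1 | intermediate
16 | (3,4-dimethoxyphenyl)[3-isopropoxy-2-methoxy-6-[(E)-3-methoxy-3-oxoprop-1-enyl]phenyl]ketene (formed in the flask) | COC(=O)/C=C/c1ccc(OC(C)C)c(OC)c1C(=C=O)c1ccc(OC)c(OC)c1 | intermediate
17 | methyl 1-(3,4-dimethoxyphenyl)-7-isopropoxy-8-methoxy-2-oxo-2,3-dihydronaphthalene-3-carboxylate (racemic, ring B as ortho-quinodimethane, formed in the flask) | COC(=O)C1C=C2C=CC(OC(C)C)=C(OC)C2=C(c2ccc(OC)c(OC)c2)C1=O | intermediate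
18 | methyl 1-(3,4-dimethoxyphenyl)-2-hydroxy-7-isopropoxy-8-methoxynaphthalene-3-carboxylate | COC(=O)c1cc2ccc(OC(C)C)c(OC)c2c(-c2ccc(OC)c(OC)c2)c1O | intermediate
19 | 1-(3,4-dimethoxyphenyl)-3-(hydroxymethyl)-7-isopropoxy-8-methoxynaphthalen-2-ol | OCc1cc2ccc(OC(C)C)c(OC)c2c(-c2ccc(OC)c(OC)c2)c1O | intermediate
20 | 1-(3,4-dimethoxyphenyl)-2-hydroxy-7-isopropoxy-8-methoxynaphthalene-3-carbaldehyde | O=Cc1cc2ccc(OC(C)C)c(OC)c2c(-c2ccc(OC)c(OC)c2)c1O | intermediate
21 | 2,7-bis(dichloroboryloxy)-1-(3,4-dimethoxyphenyl)-8-methoxynaphthalene-3-carbaldehyde (formed in the flask) | COc1ccc(-c2c(OB(Cl)Cl)c(C=O)cc3ccc(OB(Cl)Cl)c(OC)c23)cc1OC | intermediate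
22 | vitrofolal B, 1-(3,4-dimethoxyphenyl)-2,7-dihydroxy-8-methoxynaphthalene-3-carbaldehyde | COc1ccc(-c2c(O)c(C=O)cc3ccc(O)c(OC)c23)cc1OC | target

Total step count: 12. Longest linear sequence: 11 steps (1 to 22 by steps 1, 2 and 4–12); step 3 is a one-step side branch from 7.

Steps most likely to fail

Step 9.
- **Risk:** The crowded diarylketene may not reach the coiled conformation that closure needs, and the temporary loss of ring B aromaticity raises the barrier. The ketene could then drain away by acylation of the product naphthol, by capture of traces of water or by oligomerization.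
- **Change of approach:** The fallback closes ring A at C3–C4 by an intramolecular Knoevenagel condensation. It sets out from 6 and comes back at 18.
- α-Arylation as in step 4, but with commercial methyl (3,4-dimethoxyphenyl)acetate, should give methyl 2-(3,4-dimethoxyphenyl)-2-[6-(1,3-dioxolan-2-yl)-3-isopropoxy-2-methoxyphenyl]acetate F1.
- LiOH in aqueous THF–MeOH, followed by acidification with citric acid, should give 2-(3,4-dimethoxyphenyl)-2-[6-(1,3-dioxolan-2-yl)-3-isopropoxy-2-methoxyphenyl]acetic acid F2 with the acetal intact.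
- 1,1'-Carbonyldiimidazole converts it into the acyl imidazole F3. This acylates Mg(O2CCH2CO2Me)2 at carbon with loss of CO2 to give methyl 4-(3,4-dimethoxyphenyl)-4-[6-(1,3-dioxolan-2-yl)-3-isopropoxy-2-methoxyphenyl]-3-oxobutanoate F4.
- PPTS in wet acetone frees methyl 4-(3,4-dimethoxyphenyl)-4-(6-formyl-3-isopropoxy-2-methoxyphenyl)-3-oxobutanoate F5.
- Piperidinium acetate in toluene condenses the active methylene (C3) with the formyl carbon (C4) to give methyl 1-(3,4-dimethoxyphenyl)-7-isopropoxy-8-methoxy-2-oxo-1,2-dihydronaphthalene-3-carboxylate F6, which tautomerises to 18.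

Step 4.
- **Risk:** Oxidative addition and enolate transfer at a bromide flanked by OMe and the dioxolane may be slow with a bulky secondary benzylic enolate. Protodebromination of the aryl bromide and decay of the enolate could then take over.
- **Change of approach:** The fallback makes the hindered bond with the smallest possible nucleophile and forms the diaryl carbon with an unhindered bromide. It sets out from 6 and comes back at 10.
- Negishi-type coupling of 6 with the Reformatsky reagent BrZnCH2CO2t-Bu (Pd(dba)2, P(t-Bu)3, THF, rt to 60 °C) should give tert-butyl 2-[6-(1,3-dioxolan-2-yl)-3-isopropoxy-2-methoxyphenyl]acetate F7.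
- α-Arylation of F7 with commercial 4-bromo-1,2-dimethoxybenzene (LiN(SiMe3)2, Pd(dba)2, P(t-Bu)3, toluene) should give 10.

Step 1.
- **Risk:** Metalation may be incomplete or may stray to C5 or C6. The amino alkoxide may also revert, so that n-BuLi adds to the aldehyde.
- **Change of approach:** The fallback masks the aldehyde permanently before the metalation and uses the neutral acetal as the directing group. It sets out from 1 and comes back at 6, bypassing 5.
- Acetalization of 1 (ethylene glycol, TsOH, toluene, Dean–Stark) should give 2-(4-isopropoxy-3-methoxyphenyl)-1,3-dioxolane F8.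
- n-BuLi in Et2O–THF at 0 °C removes the hydrogen between the acetal and the methoxy group (cooperative 1,3-direction) to give 2-(2-lithio-4-isopropoxy-3-methoxyphenyl)-1,3-dioxolane F9.
- A quench with BrCl2C–CCl2Br delivers 6 directly.

Further compounds
F1 | step 9 | methyl 2-(3,4-dimethoxyphenyl)-2-[6-(1,3-dioxolan-2-yl)-3-isopropoxy-2-methoxyphenyl]acetate (racemic) | COC(=O)C(c1ccc(OC)c(OC)c1)c1c(C2OCCO2)ccc(OC(C)C)c1OC
F2 | step 9 | 2-(3,4-dimethoxyphenyl)-2-[6-(1,3-dioxolan-2-yl)-3-isopropoxy-2-methoxyphenyl]acetic acid (racemic) | OC(=O)C(c1ccc(OC)c(OC)c1)c1c(C2OCCO2)ccc(OC(C)C)c1OC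
F3 | step 9 | 2-(3,4-dimethoxyphenyl)-2-[6-(1,3-dioxolan-2-yl)-3-isopropoxy-2-methoxyphenyl]-1-(imidazol-1-yl)ethanone (acyl imidazole, racemic) | O=C(n1ccnc1)C(c1ccc(OC)c(OC)c1)c1c(C2OCCO2)ccc(OC(C)C)c1OC
F4 | step 9 | methyl 4-(3,4-dimethoxyphenyl)-4-[6-(1,3-dioxolan-2-yl)-3-isopropoxy-2-methoxyphenyl]-3-oxobutanoate (racemic) | COC(=O)CC(=O)C(c1ccc(OC)c(OC)c1)c1c(C2OCCO2)ccc(OC(C)C)c1OC
F5 | step 9 | methyl 4-(3,4-dimethoxyphenyl)-4-(6-formyl-3-isopropoxy-2-methoxyphenyl)-3-oxobutanoate (racemic) | COC(=O)CC(=O)C(c1ccc(OC)c(OC)c1)c1c(C=O)ccc(OC(C)C)c1OC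
F6 | step 9 | methyl 1-(3,4-dimethoxyphenyl)-7-isopropoxy-8-methoxy-2-oxo-1,2-dihydronaphthalene-3-carboxylate (racemic) | COC(=O)C1=Cc2ccc(OC(C)C)c(OC)c2C(c2ccc(OC)c(OC)c2)C1=O
F7 | step 4 | tert-butyl 2-[6-(1,3-dioxolan-2-yl)-3-isopropoxy-2-methoxyphenyl]acetate | CC(C)(C)OC(=O)Cc1c(C2OCCO2)ccc(OC(C)C)c1OC
F8 | step 1 | 2-(4-isopropoxy-3-methoxyphenyl)-1,3-dioxolane | COc1cc(C2OCCO2)ccc1OC(C)C
F9 | step 1 | 2-(2-lithio-4-isopropoxy-3-methoxyphenyl)-1,3-dioxolane | COc1c([Li])c(C2OCCO2)ccc1OC(C)C
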